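**Plan**

- Retrosynthesis: the target is cut first at O1–C7a (ethanol exchange at a vinylogous ester). The carbocycle is then cut in one operation at C5–C6, C6–C7, C7a–C3a and C3a–C4, leaving an acyclic diazo ketone and ethoxyacetylene. The diazo ketone is cut at the ketone–alkyne bond and at C2–C3 (crotylation).
- Forward: the C2–C3 chain is made first and extended to the diazo ketone. The six-membered ring (C3a, C4, C5, C6, C7, C7a) then arises in a Wolff shift / [2+2] / four-electron opening / six-electron closure cascade. The dihydrofuran ring (O1, C2, C3, C3a, C7a) is closed last.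
- Enabling feature (benzofuran numbering): the oxygen on C7a is meta to the C6 carbonyl and C5 is quaternary (allyl, OMe). This is the pattern a vinylketene and an alkoxyalkyne deliver when the dienone cannot enolise to a phenol.
- Stereochemistry: C2 and C3 (both S, trans) come from a phosphoric acid catalysed anti crotylboration. C5 (R) is set in the electrocyclisation under weak substrate control and is secured by separation and photochemical recycling.

Key step: step 9

Assumption: the (R)-configured TRIP acid is taken to give the 1R carbinol from aromatic aldehydes in crotylboration, so the (S)-acid is specified for the 1S,2S alcohol; if the sense is opposite, the antipodal acid is used with no other change.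

**Route**

Step 1
Reactants: 1 3,4,5-trimethoxybenzaldehyde; 2 (E)-crotylboronic acid pinacol ester
Product: 3 (1S,2S)-2-methyl-1-(3,4,5-trimethoxyphenyl)but-3-en-1-ol
Conditions: 2 (1.2 equiv), (S)-TRIP phosphoric acid (5 mol %), PhMe, −30 °C; aq. NaHCO3
Reagents that add atoms: none
Why: Chiral phosphoric acid catalysed crotylboration runs through a closed chair transition state, so the E boronate gives the anti adduct, and (S)-3,3'-bis(2,4,6-triisopropylphenyl)-1,1'-binaphthyl-2,2'-diyl hydrogen phosphate, hydrogen-bonded to a boronate oxygen and the formyl hydrogen, selects the aldehyde face that gives the 1S,2S alcohol.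

Step 2
Reactants: 3 (1S,2S)-2-methyl-1-(3,4,5-trimethoxyphenyl)but-3-en-1-ol
Product: 4 (1S,2S)-2-methyl-1-(3,4,5-trimethoxyphenyl)butane-1,4-diol
Conditions: 9-BBN (2.2 equiv), THF, 0 °C to rt; then NaOH, H2O2, 0 °C
Reagents that add atoms: hydrogen peroxide, OO
Why: Hydroboration–oxidation with the bulky borane places boron on the terminal carbon and replaces it by hydroxyl with retention, which gives the primary alcohol and leaves both stereocentres untouched.

Step 3
Reactants: 4 (1S,2S)-2-methyl-1-(3,4,5-trimethoxyphenyl)butane-1,4-diol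
Product: 6 (4S,5S)-4-methyl-5-(3,4,5-trimethoxyphenyl)dihydrofuran-2(3H)-one, via lactol 5 (not isolated)
Conditions: TEMPO (20 mol %), PhI(OAc)2 (2.5 equiv), CH2Cl2, rt
Reagents that add atoms: none
Why: Oxoammonium (TEMPO) oxidation takes the primary alcohol in preference to the hindered secondary benzylic one, the hydroxy aldehyde closes to lactol 5 and a second oxidation gives the trans lactone (oxidative lactonisation of a 1,4-diol).

Step 4
Reactants: 6 (4S,5S)-4-methyl-5-(3,4,5-trimethoxyphenyl)dihydrofuran-2(3H)-one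
Product: 7 (3S,4S)-4-hydroxy-N-methoxy-N,3-dimethyl-4-(3,4,5-trimethoxyphenyl)butanamide
Conditions: MeNH(OMe)·HCl (3 equiv), i-PrMgCl (6 equiv), THF, −20 to 0 °C; cold aq. NH4Cl
Reagents that add atoms: N,O-dimethylhydroxylamine hydrochloride, CNOC.Cl
Why: Weinreb aminolysis, in which ClMgN(OMe)Me made in the flask opens the lactone by acyl substitution and the product stays as its magnesium alkoxide until the cold quench, which holds back relactonisation.

Step 5
Reactants: 7 (3S,4S)-4-hydroxy-N-methoxy-N,3-dimethyl-4-(3,4,5-trimethoxyphenyl)butanamide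
Product: 8 (3S,4S)-4-(tert-butyldimethylsilyloxy)-N-methoxy-N,3-dimethyl-4-(3,4,5-trimethoxyphenyl)butanamide
Conditions: TBSOTf (1.3 equiv), 2,6-lutidine (2 equiv), CH2Cl2, −78 to 0 °C (crude 7 used at once)
Reagents that add atoms: tert-butyldimethylsilyl trifluoromethanesulfonate, CC(C)(C)[Si](C)(C)OS(=O)(=O)C(F)(F)F
Why: Silylation of the secondary benzylic alcohol with the silyl triflate and a hindered pyridine base is fast enough at low temperature to outrun relactonisation of the gamma-hydroxy amide, and the silyl ether survives amide bases, azide transfer and light.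

Step 6
Reactants: 8 (3S,4S)-4-(tert-butyldimethylsilyloxy)-N-methoxy-N,3-dimethyl-4-(3,4,5-trimethoxyphenyl)butanamide; 9 pent-1-en-4-yne
Product: 10 (8S,9S)-9-(tert-butyldimethylsilyloxy)-8-methyl-9-(3,4,5-trimethoxyphenyl)non-1-en-4-yn-6-one
Conditions: 9 (2.5 equiv), n-BuLi (2.3 equiv), THF, −78 °C; then 8, −78 to −20 °C; cold aq. NH4Cl
Reagents that add atoms: none
Why: Weinreb ketone synthesis, in which the alkyne C–H is far more acidic than the allylic–propargylic methylene, the lithium acetylide adds once because the chelated tetrahedral adduct persists until the quench, and the ynone appears only on cold mildly acidic work-up.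

Step 7
Reactants: 10 (8S,9S)-9-(tert-butyldimethylsilyloxy)-8-methyl-9-(3,4,5-trimethoxyphenyl)non-1-en-4-yn-6-one
Product: 11 (4E,8S,9S)-9-(tert-butyldimethylsilyloxy)-4-methoxy-8-methyl-9-(3,4,5-trimethoxyphenyl)nona-1,4-dien-6-one
Conditions: MeOH (10 equiv), PMe3 (10 mol %), CH2Cl2, 0 °C
Reagents that add atoms: methanol, CO
Why: Phosphine-catalysed oxa-Michael addition of methanol to the ynone gives the beta-methoxy enone, expected as the more stable E isomer with methoxy trans to the carbonyl, while only a catalytic amount of methoxide is present near the skipped diene.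

Step 8
Reactants: 11 (4E,8S,9S)-9-(tert-butyldimethylsilyloxy)-4-methoxy-8-methyl-9-(3,4,5-trimethoxyphenyl)nona-1,4-dien-6-one
Product: 13 (4E,8S,9S)-9-(tert-butyldimethylsilyloxy)-7-diazo-4-methoxy-8-methyl-9-(3,4,5-trimethoxyphenyl)nona-1,4-dien-6-one, via trifluoroacetyl diketone 12 (not isolated)
Conditions: LiN(SiMe3)2 (1.1 equiv), THF, −78 °C; CF3CO2CH2CF3 (1.2 equiv), −78 °C; brief cold 5% aq. HCl wash; crude 12, 4-AcNHC6H4SO2N3 (1.5 equiv), Et3N (1.5 equiv), H2O (1 equiv), MeCN, rt
Reagents that add atoms: 4-acetamidobenzenesulfonyl azide, CC(=O)Nc1ccc(cc1)S(=O)(=O)N=[N+]=[N-]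
Why: Detrifluoroacetylative diazo transfer, in which kinetic deprotonation of the vinylogous ester takes place at the alpha-prime methylene C7, the enolate is acylated to diketone 12, and the sulfonyl azide then delivers the diazo group to the doubly activated carbon with transfer of the trifluoroacetyl group to the sulfonamide.

Step 9
Reactants: 13 (4E,8S,9S)-9-(tert-butyldimethylsilyloxy)-7-diazo-4-methoxy-8-methyl-9-(3,4,5-trimethoxyphenyl)nona-1,4-dien-6-one; 14 ethoxyacetylene
Product: 18 (6R)-6-allyl-3-ethoxy-6-methoxy-4-[(1S,2S)-1-(tert-butyldimethylsilyloxy)-1-(3,4,5-trimethoxyphenyl)propan-2-yl]cyclohexa-2,4-dien-1-one, via vinylketene 15 (not isolated), via cyclobutenone 16 (not isolated), via dienylketene 17 (not isolated)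
Conditions: 14 (5 equiv), ClCH2CH2Cl (0.1 M), hν 254 nm (low-pressure Hg lamps, Vycor), rt, until 13 is consumed; then 70 °C in the dark, 2 h; chromatographic separation of the C5 epimers
Reagents that add atoms: none
Why: Light expels N2 from 13 with 1,2-shift of the methoxydienyl group from the carbonyl carbon (C6) to the diazo carbon (C3a, new C3a–C4 bond) to give vinylketene 15, and the nucleophilic CH carbon of 14 then bonds to the ketene carbon C6 while its oxygen-bearing carbon bonds to C3a in a [2+2] cycloaddition that closes the four-membered ring of 16. Conrotatory four-electron opening of 16 cuts C3a–C6 to give dienylketene 17, and the six-membered ring is closed by thermal disrotatory six-electron electrocyclisation between C6 and the enol ether carbon C5. The closest known reaction type is the vinylketene–alkoxyalkyne aromatic annulation in its photochemical Wolff form (Danheiser annulation), which here must stop at the 2,4-cyclohexadienone because C5 carries allyl and methoxy and no hydrogen for enolisation to a phenol. C5 is the only new stereocentre and is set by the helical sense in which 17 coils before closure, biased only by the C3 stereocentre on the C3a side chain, so substrate control is expected to be modest. The step needs alkenyl rather than alkyl migration, which is secured because the alkenyl group is the only substituent on the carbonyl carbon, and the head-to-tail regiochemistry of the cycloaddition, which the polarisation of the ynol ether secures. It also needs one face of C5, which is met by chromatographic separation and by returning material of the wrong C5 configuration to the open dienylketene with near-UV light (about 350 nm) for thermal reclosure.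

Step 10
Reactants: 18 (6R)-6-allyl-3-ethoxy-6-methoxy-4-[(1S,2S)-1-(tert-butyldimethylsilyloxy)-1-(3,4,5-trimethoxyphenyl)propan-2-yl]cyclohexa-2,4-dien-1-one
Product: 19 (6R)-6-allyl-3-ethoxy-4-[(1S,2S)-1-hydroxy-1-(3,4,5-trimethoxyphenyl)propan-2-yl]-6-methoxycyclohexa-2,4-dien-1-one
Conditions: HF·pyridine, pyridine, THF, 0 °C to rt
Reagents that add atoms: none
Why: Fluoride-mediated desilylation under buffered, weakly acidic conditions cleaves the Si–O bond without generating an alkoxide, so the dienone, the enol ether and the benzylic C2–O bond stay intact.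

Step 11
Reactants: 19 (6R)-6-allyl-3-ethoxy-4-[(1S,2S)-1-hydroxy-1-(3,4,5-trimethoxyphenyl)propan-2-yl]-6-methoxycyclohexa-2,4-dien-1-one
Product: 20 (2S,3S,5R)-5-allyl-5-methoxy-3-methyl-2-(3,4,5-trimethoxyphenyl)-2,3-dihydro-1-benzofuran-6(5H)-one
Conditions: PPTS (20 mol %), 4 Å MS, PhMe, 45 °C
Reagents that add atoms: none
Why: Acid-catalysed vinylogous transesterification, in which the C2 hydroxyl adds to C7a of the beta-ethoxy enone in a 5-exo-trig sense and ethanol is expelled (addition–elimination), closes ring O1–C2–C3–C3a–C7a without breaking a bond at C2, C3 or C5, so the trans 2-aryl-3-methyl relationship and the C5 configuration are carried over unchanged.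

**Compound list**

1 | 3,4,5-trimethoxybenzaldehyde | COc1cc(C=O)cc(OC)c1OC | starting material
2 | (E)-crotylboronic acid pinacol ester | C/C=C/CB1OC(C)(C)C(C)(C)O1 | starting material
3 | (1S,2S)-2-methyl-1-(3,4,5-trimethoxyphenyl)but-3-en-1-ol | C=C[C@H](C)[C@H](O)c1cc(OC)c(OC)c(OC)c1 | intermediate
4 | (1S,2S)-2-methyl-1-(3,4,5-trimethoxyphenyl)butane-1,4-diol | OCC[C@H](C)[C@H](O)c1cc(OC)c(OC)c(OC)c1 | intermediate
5 | (4S,5S)-4-methyl-5-(3,4,5-trimethoxyphenyl)tetrahydrofuran-2-ol (lactol, both anomers) | OC1C[C@H](C)[C@@H](c2cc(OC)c(OC)c(OC)c2)O1 | intermediate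
6 | (4S,5S)-4-methyl-5-(3,4,5-trimethoxyphenyl)dihydrofuran-2(3H)-one | O=C1C[C@H](C)[C@@H](c2cc(OC)c(OC)c(OC)c2)O1 | intermediate
7 | (3S,4S)-4-hydroxy-N-methoxy-N,3-dimethyl-4-(3,4,5-trimethoxyphenyl)butanamide | CON(C)C(=O)C[C@H](C)[C@H](O)c1cc(OC)c(OC)c(OC)c1 | intermediate
8 | (3S,4S)-4-(tert-butyldimethylsilyloxy)-N-methoxy-N,3-dimethyl-4-(3,4,5-trimethoxyphenyl)butanamide | CON(C)C(=O)C[C@H](C)[C@H](O[Si](C)(C)C(C)(C)C)c1cc(OC)c(OC)c(OC)c1 | intermediate
9 | pent-1-en-4-yne | C=CCC#C | starting material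
10 | (8S,9S)-9-(tert-butyldimethylsilyloxy)-8-methyl-9-(3,4,5-trimethoxyphenyl)non-1-en-4-yn-6-one | C=CCC#CC(=O)C[C@H](C)[C@H](O[Si](C)(C)C(C)(C)C)c1cc(OC)c(OC)c(OC)c1 | intermediate
11 | (4E,8S,9S)-9-(tert-butyldimethylsilyloxy)-4-methoxy-8-methyl-9-(3,4,5-trimethoxyphenyl)nona-1,4-dien-6-one | C=CC/C(OC)=C\C(=O)C[C@H](C)[C@H](O[Si](C)(C)C(C)(C)C)c1cc(OC)c(OC)c(OC)c1 | intermediate
12 | (4E,8S,9S)-9-(tert-butyldimethylsilyloxy)-4-methoxy-8-methyl-7-(trifluoroacetyl)-9-(3,4,5-trimethoxyphenyl)nona-1,4-dien-6-one (C7 epimers and enol forms) | C=CC/C(OC)=C\C(=O)C(C(=O)C(F)(F)F)[C@H](C)[C@H](O[Si](C)(C)C(C)(C)C)c1cc(OC)c(OC)c(OC)c1 | intermediate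
13 | (4E,8S,9S)-9-(tert-butyldimethylsilyloxy)-7-diazo-4-methoxy-8-methyl-9-(3,4,5-trimethoxyphenyl)nona-1,4-dien-6-one | C=CC/C(OC)=C\C(=O)C(=[N+]=[N-])[C@H](C)[C@H](O[Si](C)(C)C(C)(C)C)c1cc(OC)c(OC)c(OC)c1 | intermediate
14 | ethoxyacetylene | C#COCC | starting material
15 | (3S,4S)-4-(tert-butyldimethylsilyloxy)-2-[(1E)-2-methoxypenta-1,4-dien-1-yl]-3-methyl-4-(3,4,5-trimethoxyphenyl)but-1-en-1-one (vinylketene) | C=CC/C(OC)=C\C(=C=O)[C@H](C)[C@H](O[Si](C)(C)C(C)(C)C)c1cc(OC)c(OC)c(OC)c1 | intermediate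
16 | 4-[(1S,2S)-1-(tert-butyldimethylsilyloxy)-1-(3,4,5-trimethoxyphenyl)propan-2-yl]-3-ethoxy-4-[(1E)-2-methoxypenta-1,4-dien-1-yl]cyclobut-2-en-1-one (both C4 epimers) | C=CC/C(OC)=C\C1(C(=O)C=C1OCC)[C@H](C)[C@H](O[Si](C)(C)C(C)(C)C)c2cc(OC)c(OC)c(OC)c2 | intermediate
17 | (3E,5E)-4-[(1S,2S)-1-(tert-butyldimethylsilyloxy)-1-(3,4,5-trimethoxyphenyl)propan-2-yl]-3-ethoxy-6-methoxynona-1,3,5,8-tetraen-1-one (dienylketene, ketene arm and methoxydienyl arm cis) | C=CC/C(OC)=C\C(=C(\OCC)C=C=O)[C@H](C)[C@H](O[Si](C)(C)C(C)(C)C)c1cc(OC)c(OC)c(OC)c1 | intermediate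
18 | (6R)-6-allyl-3-ethoxy-6-methoxy-4-[(1S,2S)-1-(tert-butyldimethylsilyloxy)-1-(3,4,5-trimethoxyphenyl)propan-2-yl]cyclohexa-2,4-dien-1-one | C=CC[C@@]1(OC)C=C([C@H](C)[C@H](O[Si](C)(C)C(C)(C)C)c2cc(OC)c(OC)c(OC)c2)C(OCC)=CC1=O | intermediate
19 | (6R)-6-allyl-3-ethoxy-4-[(1S,2S)-1-hydroxy-1-(3,4,5-trimethoxyphenyl)propan-2-yl]-6-methoxycyclohexa-2,4-dien-1-one | C=CC[C@@]1(OC)C=C([C@H](C)[C@H](O)c2cc(OC)c(OC)c(OC)c2)C(OCC)=CC1=O | intermediate
20 | (2S,3S,5R)-5-allyl-5-methoxy-3-methyl-2-(3,4,5-trimethoxyphenyl)-2,3-dihydro-1-benzofuran-6(5H)-one | C=CC[C@@]1(OC)C=C2C(=CC1=O)O[C@H](c1cc(OC)c(OC)c(OC)c1)[C@H]2C | target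

**Step count**

Total steps: 11. Longest linear sequence: 11 steps (1 to 20).

**Steps most likely to fail**

Step 9. The excited diazo ketone may leave through a free ketocarbene (1,2-hydride shift from C3–H) instead of the concerted Wolff shift. The dienone may also undergo secondary photolysis while irradiation continues, the volatile ynol ether may be lost, and the face preference at C5 may be small. The fallback takes light out of the annulation; it sets out from 13 and returns at 18.
- A short irradiation of 13 (254 nm) in THF–water with NaHCO3 traps the ketene as it forms. Acidification to pH 5 should give (3E)-2-[(1S,2S)-1-(tert-butyldimethylsilyloxy)-1-(3,4,5-trimethoxyphenyl)propan-2-yl]-4-methoxyhepta-3,6-dienoic acid F1 (both C2 epimers).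
- 1-Chloro-N,N,2-trimethylprop-1-en-1-amine in CH2Cl2 converts it under neutral conditions into (3E)-2-[(1S,2S)-1-(tert-butyldimethylsilyloxy)-1-(3,4,5-trimethoxyphenyl)propan-2-yl]-4-methoxyhepta-3,6-dienoyl chloride F2.
- Slow addition of Et3N to F2 and 14 in ClCH2CH2Cl at rt, then 70 °C, all in the dark, regenerates vinylketene 15 by dehydrochlorination. From there 15 continues through 16 and 17 to 18, and the route is rejoined at step 10.

Step 8. Deprotonation may occur at the doubly activated C3 methylene (between the enol ether carbon and the vinyl group) in competition with C7, with drift of the terminal alkene into conjugation. C-acylation of the hindered enolate may also be slow. The fallback carries the terminal alkene as a 3-(phenylselanyl)propyl group through all base-mediated steps; it sets out from 8 and returns at 13.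
- 5-Chloropent-1-yne and PhSeNa (from PhSeSePh and NaBH4 in EtOH) give phenyl(pent-4-yn-1-yl)selane F3.
- Its lithium acetylide (n-BuLi, THF, −78 °C) adds to 8 to give (8S,9S)-9-(tert-butyldimethylsilyloxy)-8-methyl-1-(phenylselanyl)-9-(3,4,5-trimethoxyphenyl)non-4-yn-6-one F4.
- Methanol addition as in step 7 gives (4E,8S,9S)-9-(tert-butyldimethylsilyloxy)-4-methoxy-8-methyl-1-(phenylselanyl)-9-(3,4,5-trimethoxyphenyl)non-4-en-6-one F5.
- LiN(SiMe3)2 and CF3CO2CH2CF3 then give (4E,8S,9S)-9-(tert-butyldimethylsilyloxy)-4-methoxy-8-methyl-1-(phenylselanyl)-7-(trifluoroacetyl)-9-(3,4,5-trimethoxyphenyl)non-4-en-6-one F6, now with only ordinary alkyl C–H next to the enol ether.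
- The sulfonyl azide of step 8 converts it into (4E,8S,9S)-9-(tert-butyldimethylsilyloxy)-7-diazo-4-methoxy-8-methyl-1-(phenylselanyl)-9-(3,4,5-trimethoxyphenyl)non-4-en-6-one F7.
- H2O2 with pyridine in CH2Cl2 at 0 °C oxidises selenium to (4E,8S,9S)-9-(tert-butyldimethylsilyloxy)-7-diazo-4-methoxy-8-methyl-1-(phenylseleninyl)-9-(3,4,5-trimethoxyphenyl)non-4-en-6-one F8. Its syn elimination at rt to 40 °C unveils the allyl group and returns 13 for step 9.

Step 7. The phosphonium methoxide ion pair may shuttle protons at the C3 methylene of the enynone, with isomerisation to allenyl and conjugated dienyl ketones or addition at the wrong carbon. The fallback activates the alkyne as an electrophile instead of using a nucleophilic catalyst; it sets out from 10 and returns at 11.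
- Ph3PAuNTf2 (2 mol %) in MeOH at rt should add methanol twice at C4, the carbon remote from the carbonyl, to give (8S,9S)-9-(tert-butyldimethylsilyloxy)-4,4-dimethoxy-8-methyl-9-(3,4,5-trimethoxyphenyl)non-1-en-6-one F9.
- PPTS in toluene at 60 °C then expels one methanol towards the carbonyl side, which gives the conjugated enol ether 11 and rejoins the route at step 8.

Further compounds
F1 | step 9 | (3E)-2-[(1S,2S)-1-(tert-butyldimethylsilyloxy)-1-(3,4,5-trimethoxyphenyl)propan-2-yl]-4-methoxyhepta-3,6-dienoic acid | C=CC/C(OC)=C\C(C(=O)O)[C@H](C)[C@H](O[Si](C)(C)C(C)(C)C)c1cc(OC)c(OC)c(OC)c1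
F2 | step 9 | (3E)-2-[(1S,2S)-1-(tert-butyldimethylsilyloxy)-1-(3,4,5-trimethoxyphenyl)propan-2-yl]-4-methoxyhepta-3,6-dienoyl chloride | C=CC/C(OC)=C\C(C(=O)Cl)[C@H](C)[C@H](O[Si](C)(C)C(C)(C)C)c1cc(OC)c(OC)c(OC)c1
F3 | step 8 | phenyl(pent-4-yn-1-yl)selane | C#CCCC[Se]c1ccccc1
F4 | step 8 | (8S,9S)-9-(tert-butyldimethylsilyloxy)-8-methyl-1-(phenylselanyl)-9-(3,4,5-trimethoxyphenyl)non-4-yn-6-one | O=C(C#CCCC[Se]c1ccccc1)C[C@H](C)[C@H](O[Si](C)(C)C(C)(C)C)c1cc(OC)c(OC)c(OC)c1
F5 | step 8 | (4E,8S,9S)-9-(tert-butyldimethylsilyloxy)-4-methoxy-8-methyl-1-(phenylselanyl)-9-(3,4,5-trimethoxyphenyl)non-4-en-6-one | c1ccccc1[Se]CCC/C(OC)=C\C(=O)C[C@H](C)[C@H](O[Si](C)(C)C(C)(C)C)c1cc(OC)c(OC)c(OC)c1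
F6 | step 8 | (4E,8S,9S)-9-(tert-butyldimethylsilyloxy)-4-methoxy-8-methyl-1-(phenylselanyl)-7-(trifluoroacetyl)-9-(3,4,5-trimethoxyphenyl)non-4-en-6-one | c1ccccc1[Se]CCC/C(OC)=C\C(=O)C(C(=O)C(F)(F)F)[C@H](C)[C@H](O[Si](C)(C)C(C)(C)C)c1cc(OC)c(OC)c(OC)c1
F7 | step 8 | (4E,8S,9S)-9-(tert-butyldimethylsilyloxy)-7-diazo-4-methoxy-8-methyl-1-(phenylselanyl)-9-(3,4,5-trimethoxyphenyl)non-4-en-6-one | c1ccccc1[Se]CCC/C(OC)=C\C(=O)C(=[N+]=[N-])[C@H](C)[C@H](O[Si](C)(C)C(C)(C)C)c1cc(OC)c(OC)c(OC)c1
F8 | step 8 | (4E,8S,9S)-9-(tert-butyldimethylsilyloxy)-7-diazo-4-methoxy-8-methyl-1-(phenylseleninyl)-9-(3,4,5-trimethoxyphenyl)non-4-en-6-one | O=[Se](c1ccccc1)CCC/C(OC)=C\C(=O)C(=[N+]=[N-])[C@H](C)[C@H](O[Si](C)(C)C(C)(C)C)c1cc(OC)c(OC)c(OC)c1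
F9 | step 7 | (8S,9S)-9-(tert-butyldimethylsilyloxy)-4,4-dimethoxy-8-methyl-9-(3,4,5-trimethoxyphenyl)non-1-en-6-one | C=CCC(OC)(OC)CC(=O)C[C@H](C)[C@H](O[Si](C)(C)C(C)(C)C)c1cc(OC)c(OC)c(OC)c1
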